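## Remarks on the chemistry

- The target has no stereocentre, and its only non-aromatic C=C bond carries two equal methyl groups, so no configuration has to be set or protected anywhere.
- The regiochemistry of 8, 12 and 15 was re-derived atom by atom: silyl-bearing carbon → C4a, triflate-bearing carbon → C8a, acetal oxygen → O5, methyl ether → O7. The three structures are consistent and need no correction.
- 4-Iodoresorcinol and propiolic acid are taken as commercial. The iodide is preferred to the bromide because it couples with propiolic acid in one step at a temperature at which the arylpropiolic acid keeps its carboxyl group.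

## Structural features

The target is a flavone: benzo ring A is fused to the 4-pyranone ring C through the C4a–C8a bond, and the 2,4-dihydroxyphenyl ring B is attached to C2 by the single C2–C1' bond. Ring A is a phloroglucinol unit whose three oxygens are all different: the ring oxygen O1 on C8a, a free hydroxyl on C5 hydrogen-bonded to the C4 carbonyl, and a methyl ether on C7. C6 carries a 3-methyl-2-oxobutyl chain, C8 is the only unsubstituted carbon of ring A, and ring C carries a prenyl group on C3. There is no stereocentre, so the problem is one of regio- and chemoselectivity only. The fragile groups are the prenyl alkene (acid, electrophilic halogen, oxidants), the benzylic ketone next to the C5 hydroxyl (enolisable, and able to cyclodehydrate to a furan under strong acid), the electron-rich ring B, and the pyranone, which opens with hard nucleophiles. The real difficulty lies in ring A: three oxygens must be told apart, carbon must go to C6 and not to C8, and C3 must be alkylated in a molecule with many other reactive positions. The key step uses the fact that C4a and C8a are neighbouring ring A carbons bearing the acyl carbon C4 and the oxygen O1. This is the pattern left when an aryne spanning C4a–C8a inserts into the C–O bond of a carboxylic acid, and the C5 oxygen, ortho to C4a, polarises that aryne so that oxygen goes to C8a and the acyl carbon to C4a.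

## Logic of the disconnections

25 ⇒ 24. The two aryl O–CH2 acetal bonds on ring B are the last to be cleaved in the forward sense. Keeping these hydroxyls masked shields ring B from fluoride, amide base, Lewis acid and quinone methide chemistry. The gain is in functional groups only. The forward step needs acid mild enough to spare the alkene and the hydroxy ketone of 25.

24 ⇒ 20 + 21. The bond between the benzylic CH2 on C6 and the ketone carbon is cut. This gives an electrophilic one-carbon unit on ring A (quinone methide 23, from ammonium salt 22 and hence from 20) and an acyl anion drawn from 21. The five-carbon chain is reduced to 21 and an aminomethyl handle, and no oxidant or electrophilic halogen has to meet the alkene. The forward step needs umpolung of 21 that adds to 23 faster than 23 oligomerises.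

20 ⇒ 19. The C6–CH2 bond is cut. It is made by electrophilic substitution ortho to the free C5 hydroxyl of 19, which leaves ring A of 19 without any carbon substituent. The demand is regiochemical: C6 must react, and C8, ring B and the alkene must not.

19 ⇒ 18. The acetal is put back on O5. The C5 hydroxyl is needed free only for the C6 chemistry and must be masked during the C3 metalation. The forward cleavage has to pick one of three acetal ethers, which chelation by the neighbouring C4 carbonyl makes possible.

18 ⇒ 15 + 16. The C3–CH2 bond is cut to the C3 anion 17 of 15 and to 16. C3–H is the only acidic position of 15, so the allyl group can be introduced here with a simple amide base, before any ketone or free phenol is present. The alkylation must occur at the primary carbon of 16.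

15 ⇒ 8 + 12. Three bonds are cut at once: O1–C8a, C4–C4a and O1–C2. This removes ring C and splits the skeleton into two fragments of similar size: 8 (ring A with its oxygens already differentiated) and 12 (ring B plus C2, C3 and C4). Forward, aryne 13 must take up the carboxylate of 12 in the right orientation, the aryl anion must transfer the acyl group to give 14, and the phenoxide of 14 must close in the 6-endo mode.

8 ⇒ 5. The C–Si and O–S bonds are cut back to 5 through 6 and 7. Moving silicon from oxygen to the lithiated carbon places it exactly between the two oxygens without exposing an acid-sensitive C–Si bond to acid, and the phenoxide released is the one that becomes the triflate. Halogen–lithium exchange has to outrun any other reaction of the base.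

5 ⇒ 4. One of two equivalent acetal groups is removed. The symmetric 4 is easier to obtain regiochemically pure than any unsymmetrical precursor. The price is a cleavage that must be stopped after the first acetal.

4 ⇒ 2 ⇒ 1. The C–I bond is cut to 3 and hence to 2, and the two acetal O–C bonds of 2 to 1. The carbon between the two acetal ethers is the most acidic of 2. The demand is that metalation next to the methyl ether stays minor.

12 ⇒ 10 + 11, and 10 ⇒ 9. The aryl–alkyne bond is cut, then the acetal O–C bonds. One coupling delivers the three-carbon acid complete. It must run cool enough for the carboxyl group of 12 to survive.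

## Other disconnections considered

Alternative 1: Ring A itself is cut at C4a–C8a. Forward, Mg(OMe)2 in methanol would open the 4-hydroxy-2-pyrone A1 to the triketo ester A2. Its methylene between two ketones (future C4a) would attack the ester carbon (future C8a) in a Claisen condensation and aromatise to the chalcone A3.
- In its favour: the folding imitates chalcone biosynthesis and needs no organometallic reagent, no sealed tube and no protecting group on ring A. On these points, and in avoiding the four-step precursor 8 with its non-selective mono-deprotection, it is the better plan.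
- Against it here: A3 has three free ring A hydroxyls, two of them equivalent, whereas 15 leaves the aryne step with O5, O7 and O1 already distinguished. A3 also lacks ring C, so an oxidative ring closure, a selective O7 methylation and a re-protection of O5 would have to follow before the stage of 15 is reached.
- Mechanism: both key steps are polar and base-mediated. The fate of A2 would rest on the balance between Claisen and aldol folding and on the enone surviving methoxide, while the aryne step is steered by one substituent.
- Step economy: shorter before its key step, longer after it. The later problems (C3, C6) are the same, so no net saving is expected.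

Alternative 2: The cut runs through ring B at C1'–C2' and C5'–C6'. Heating the 2-ethynylchromone A4 with the bis-silyloxy diene A5 would give a cyclohexadiene that loses methanol and its silyl groups to become the resorcinol ring of A6.
- In its favour: ring B would appear with both hydroxyls free, so no ring B protecting groups are carried and the final deprotection is lighter. The orientation follows from the polarity of A5 and is at least as secure as that of the aryne addition. On both points the alternative is the equal or the better.
- Against it: ring B is the easiest part of the molecule. A4 would already have to contain everything difficult (ring A with four different substituents, the C6 chain as a ketal, the C3 prenyl group, ring C), none of which this cut simplifies. The alkyne of A4 is activated only through the pyranone and should need prolonged heating, during which A5 could add to C2 in a conjugate sense instead.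
- Mechanism and structure: a pericyclic step with aromatisation against a polar insertion. The chosen step joins rings A and B and makes ring C, which is the larger structural gain.
- Step economy: a separate multi-step synthesis of A4 would outweigh the shorter end.

Alternative 3: Ring A is cut at C5–C6, C7–C8 and C4a–C5 (the C8–C8a bond comes from the Wolff shift). Irradiating the pyranonyl diazo ketone A7 with the 1-methoxyalkyne A8 would give a ketene that adds to the alkyne in a (2+2) sense, opens to a dienylketene and closes by 6π electrocyclisation to the phenol A9.
- In its favour: the ring A substituents would arrive in fixed positions (free C5 hydroxyl from the ketene carbon, O7 methyl from the ynol ether, C6 chain from the alkyne). Neither the C6/C8 question nor a selective acetal cleavage arises. On regiocontrol of ring A this plan is clearly better, and only three steps would remain after it.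
- Against it: A7 needs a fully substituted pyranone carrying the aryl, prenyl and diazoacetyl groups, and A8 is an acid- and heat-sensitive ynol ether. Light would meet a 4-pyranone chromophore and a prenyl alkene, both open to side reactions. The chain has to travel at the alcohol oxidation level, which creates and then destroys a racemic stereocentre and adds a desilylation and an oxidation.
- Mechanism: four pericyclic events in a row against a two-stage polar process from storable components.
- Step economy: the two elaborate precursors should make it longer overall despite its shorter end.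

Key step: step 7

## Route

Step 1
Reactants: 1 5-methoxybenzene-1,3-diol (5-methoxyresorcinol)
Product: 2 1-methoxy-3,5-bis(methoxymethoxy)benzene
Conditions: MOMCl (2.5 equiv), i-Pr2NEt, CH2Cl2, 0 °C to rt
Reagents that add atoms: chloromethyl methyl ether, COCCl
Why: Double O-alkylation of the phenols by the reactive α-chloro ether (Williamson-type acetal ether formation); the two acetal ethers are the strongest ortho-directing groups on the ring and prepare the metalation of step 2.

Step 2
Reactants: 2 1-methoxy-3,5-bis(methoxymethoxy)benzene
Product: 4 2-iodo-5-methoxy-1,3-bis(methoxymethoxy)benzene, via aryllithium 3 (not isolated)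
Conditions: n-BuLi, THF, 0 °C; then I2, −78 °C to rt
Reagents that add atoms: iodine, [I][I]
Why: Directed ortho-metalation: the carbon between the two chelating acetal ethers should be deprotonated in preference to those next to the weaker methoxy director, and the aryllithium is iodinated; the symmetric product is easily told from any minor isomer.

Step 3
Reactants: 4 2-iodo-5-methoxy-1,3-bis(methoxymethoxy)benzene
Product: 5 2-iodo-5-methoxy-3-(methoxymethoxy)phenol
Conditions: HCl (cat.), MeOH/THF, 0 °C to rt, stopped at partial conversion
Reagents that add atoms: none
Why: Acid-catalysed acetal exchange with methanol; the two groups are equivalent, so the reaction is stopped early, unchanged 4 is returned and over-cleaved diol can be re-protected as in step 1.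

Step 4
Reactants: 5 2-iodo-5-methoxy-3-(methoxymethoxy)phenol
Product: 8 5-methoxy-3-(methoxymethoxy)-2-(trimethylsilyl)phenyl trifluoromethanesulfonate, via aryl silyl ether 6 (not isolated), via lithium phenoxide 7 (not isolated)
Conditions: HMDS, THF, 65 °C, evaporate; n-BuLi, THF, −78 to −40 °C; Tf2O, −78 to 0 °C
Reagents that add atoms: hexamethyldisilazane, C[Si](C)(C)N[Si](C)(C)C; trifluoromethanesulfonic anhydride, O=S(=O)(OS(=O)(=O)C(F)(F)F)C(F)(F)F
Why: O-silylation, iodine–lithium exchange and 1,3-migration of silicon from oxygen to the aryl carbanion (retro-Brook rearrangement) place the silyl group between the two oxygens, and the phenoxide released is triflated in the same flask; the C–Si bond never sees acid.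

Step 5
Reactants: 9 4-iodobenzene-1,3-diol (4-iodoresorcinol)
Product: 10 1-iodo-2,4-bis(methoxymethoxy)benzene
Conditions: MOMCl (2.5 equiv), i-Pr2NEt, CH2Cl2, 0 °C to rt
Reagents that add atoms: chloromethyl methyl ether, COCCl
Why: Same acetal ether formation as in step 1; the acetals withstand the base, fluoride and organolithium steps that follow.

Step 6
Reactants: 10 1-iodo-2,4-bis(methoxymethoxy)benzene; 11 prop-2-ynoic acid (propiolic acid)
Product: 12 3-[2,4-bis(methoxymethoxy)phenyl]prop-2-ynoic acid
Conditions: Pd(PPh3)4 (5 mol %), DBU (2.4 equiv), DMSO, 35 °C; cold aq. citric acid work-up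
Reagents that add atoms: none
Why: Copper-free Sonogashira coupling of an aryl iodide with the amidinium salt of propiolic acid; the iodide should react at a temperature at which the arylpropiolate keeps its CO2, and leaving out copper avoids alkyne dimerisation and copper-promoted decarboxylation.

Step 7
Reactants: 8 5-methoxy-3-(methoxymethoxy)-2-(trimethylsilyl)phenyl trifluoromethanesulfonate; 12 3-[2,4-bis(methoxymethoxy)phenyl]prop-2-ynoic acid
Product: 15 2-[2,4-bis(methoxymethoxy)phenyl]-7-methoxy-5-(methoxymethoxy)chromen-4-one, via alkoxyaryne 13 (not isolated), via hydroxyaryl ynone 14 (not isolated)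
Conditions: CsF (4 equiv), 8 (1.5 equiv), THF, 125 °C, sealed tube
Reagents that add atoms: none
Why: CsF strips the silyl group from 8 and loss of triflate gives aryne 13. The caesium carboxylate of 12 adds through oxygen to the aryne carbon remote from the MOM ether (future C8a): that carbon is the more exposed, electrophilic end of the distorted triple bond, and the carbanion left on the future C4a is stabilised inductively by the adjacent C5 oxygen. This anion attacks the neighbouring ester carbonyl (4-exo-trig) and the four-membered alkoxide opens to the o-acylphenoxide 14, so the aryne has formally inserted into the acid C–O bond and O1–C8a and C4–C4a exist. The closest known reaction type is the fluoride-induced coupling of arynes with carboxylic acids to o-hydroxyaryl ketones, which with arylpropiolic acids runs on to flavones. Ring C is then closed by 6-endo-dig conjugate addition (oxa-Michael) of the phenoxide to the ynone, forming O1–C2, and protonation at C3 gives 15; no stereocentre is created. Three selectivities are needed: the orientation of the aryne addition, secured by the C5 MOM ether (the future C7 methoxy group is meta to the attacked carbon and does not oppose it); acyl transfer ahead of protonation of the aryl anion, favoured by the preformed caesium salt in aprotic THF; and 6-endo over 5-exo closure, favoured because the ynone carbon β to the carbonyl is the electrophilic one. The acetal and methyl ethers are inert to fluoride.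

Step 8
Reactants: 15 2-[2,4-bis(methoxymethoxy)phenyl]-7-methoxy-5-(methoxymethoxy)chromen-4-one; 16 1-bromo-3-methylbut-2-ene (prenyl bromide)
Product: 18 2-[2,4-bis(methoxymethoxy)phenyl]-7-methoxy-5-(methoxymethoxy)-3-(3-methylbut-2-en-1-yl)chromen-4-one, via 3-lithioflavone 17 (not isolated)
Conditions: LiN(i-Pr)2 (LDA, commercial solution), THF, −78 °C; then 16, −78 to 0 °C
Reagents that add atoms: none
Why: Carbonyl-assisted vinylic lithiation of a 2-arylchromone at C3 by a lithium amide is a known metalation, and the anion is alkylated by SN2 attack at the primary carbon of the allylic bromide; no other C–H of 15 is acidic enough for the amide base at −78 °C.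

Step 9
Reactants: 18 2-[2,4-bis(methoxymethoxy)phenyl]-7-methoxy-5-(methoxymethoxy)-3-(3-methylbut-2-en-1-yl)chromen-4-one
Product: 19 2-[2,4-bis(methoxymethoxy)phenyl]-5-hydroxy-7-methoxy-3-(3-methylbut-2-en-1-yl)chromen-4-one
Conditions: MgBr2·OEt2, Et2O/CH2Cl2, 0 °C to rt; aq. NH4Cl
Reagents that add atoms: none
Why: Chelation-controlled ether cleavage: magnesium is held between the C4 carbonyl and O5, and bromide removes the CH2OMe group from that oxygen only (the bromomethyl ether is hydrolysed on work-up); the ring B acetals have no carbonyl partner and should remain.

Step 10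
Reactants: 19 2-[2,4-bis(methoxymethoxy)phenyl]-5-hydroxy-7-methoxy-3-(3-methylbut-2-en-1-yl)chromen-4-one
Product: 20 2-[2,4-bis(methoxymethoxy)phenyl]-6-[(dimethylamino)methyl]-5-hydroxy-7-methoxy-3-(3-methylbut-2-en-1-yl)chromen-4-one
Conditions: Me2N=CH2+ I− (Eschenmoser's salt), Et3N, CH2Cl2, rt
Reagents that add atoms: N,N-dimethylmethyleneiminium iodide, C=[N+](C)C.[I-]
Why: Mannich aminomethylation of a phenol with a preformed iminium salt; the free C5 hydroxyl activates and directs to its ortho position C6, while aryl ethers and the alkene should not react with this weak electrophile.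

Step 11
Reactants: 20 2-[2,4-bis(methoxymethoxy)phenyl]-6-[(dimethylamino)methyl]-5-hydroxy-7-methoxy-3-(3-methylbut-2-en-1-yl)chromen-4-one; 21 2-methylpropanal (isobutyraldehyde)
Product: 24 2-[2,4-bis(methoxymethoxy)phenyl]-5-hydroxy-7-methoxy-6-(3-methyl-2-oxobutyl)-3-(3-methylbut-2-en-1-yl)chromen-4-one, via ammonium iodide 22 (not isolated), via quinone methide 23 (not isolated)
Conditions: MeI, MeCN, rt, evaporate; 21 (5 equiv), 3-benzyl-5-(2-hydroxyethyl)-4-methylthiazolium chloride (30 mol %), Et3N, DMF, 60 °C
Reagents that add atoms: none
Why: Quaternisation turns the amine into a leaving group and base then releases the o-quinone methide by 1,4-elimination; the Breslow intermediate formed from 21 and the thiazol-2-ylidene adds to the exocyclic methylene (Stetter-type conjugate acylation of an o-quinone methide), which restores ring A and frees the carbene. The conditions leave the prenyl alkene and the acetals alone.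

Step 12
Reactants: 24 2-[2,4-bis(methoxymethoxy)phenyl]-5-hydroxy-7-methoxy-6-(3-methyl-2-oxobutyl)-3-(3-methylbut-2-en-1-yl)chromen-4-one
Product: 25 2-(2,4-dihydroxyphenyl)-5-hydroxy-7-methoxy-6-(3-methyl-2-oxobutyl)-3-(3-methylbut-2-en-1-yl)chromen-4-one
Conditions: HCl (1 M in MeOH), rt to 40 °C
Reagents that add atoms: none
Why: Acid-catalysed methanolysis of the two aryl acetals; dilute acid at low temperature is chosen so that the prenyl alkene is not hydrated and the chelated C5 hydroxyl does not condense with the ketone.

## Compound list

1 | 5-methoxybenzene-1,3-diol (5-methoxyresorcinol) | COc1cc(O)cc(O)c1 | starting material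
2 | 1-methoxy-3,5-bis(methoxymethoxy)benzene | COCOc1cc(OC)cc(OCOC)c1 | intermediate
3 | [4-methoxy-2,6-bis(methoxymethoxy)phenyl]lithium | [Li]c1c(OCOC)cc(OC)cc1OCOC | intermediate
4 | 2-iodo-5-methoxy-1,3-bis(methoxymethoxy)benzene | COCOc1cc(OC)cc(OCOC)c1I | intermediate
5 | 2-iodo-5-methoxy-3-(methoxymethoxy)phenol | COCOc1cc(OC)cc(O)c1I | intermediate
6 | [2-iodo-5-methoxy-3-(methoxymethoxy)phenoxy]trimethylsilane | COCOc1cc(OC)cc(O[Si](C)(C)C)c1I | intermediate
7 | lithium 5-methoxy-3-(methoxymethoxy)-2-(trimethylsilyl)phenoxide | COCOc1cc(OC)cc([O-])c1[Si](C)(C)C.[Li+] | intermediate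
8 | 5-methoxy-3-(methoxymethoxy)-2-(trimethylsilyl)phenyl trifluoromethanesulfonate | COCOc1cc(OC)cc(OS(=O)(=O)C(F)(F)F)c1[Si](C)(C)C | intermediate
9 | 4-iodobenzene-1,3-diol (4-iodoresorcinol) | Oc1ccc(I)c(O)c1 | starting material
10 | 1-iodo-2,4-bis(methoxymethoxy)benzene | COCOc1ccc(I)c(OCOC)c1 | intermediate
11 | prop-2-ynoic acid (propiolic acid) | C#CC(=O)O | starting material
12 | 3-[2,4-bis(methoxymethoxy)phenyl]prop-2-ynoic acid | COCOc1ccc(C#CC(=O)O)c(OCOC)c1 | intermediate
13 | 5-methoxy-3-(methoxymethoxy)benzyne (triple bond between the former triflate and silyl carbons) | COCOC1=CC(OC)=CC#C1 | intermediate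
14 | 3-[2,4-bis(methoxymethoxy)phenyl]-1-[2-hydroxy-4-methoxy-6-(methoxymethoxy)phenyl]prop-2-yn-1-one (present as its caesium phenoxide) | COCOc1ccc(C#CC(=O)c2c(O)cc(OC)cc2OCOC)c(OCOC)c1 | intermediate
15 | 2-[2,4-bis(methoxymethoxy)phenyl]-7-methoxy-5-(methoxymethoxy)chromen-4-one | COCOc1ccc(-c2cc(=O)c3c(OCOC)cc(OC)cc3o2)c(OCOC)c1 | intermediate
16 | 1-bromo-3-methylbut-2-ene (prenyl bromide) | CC(C)=CCBr | starting material
17 | {2-[2,4-bis(methoxymethoxy)phenyl]-7-methoxy-5-(methoxymethoxy)-4-oxochromen-3-yl}lithium | [Li]c1c(-c2ccc(OCOC)cc2OCOC)oc2cc(OC)cc(OCOC)c2c1=O | intermediate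
18 | 2-[2,4-bis(methoxymethoxy)phenyl]-7-methoxy-5-(methoxymethoxy)-3-(3-methylbut-2-en-1-yl)chromen-4-one | COCOc1ccc(-c2oc3cc(OC)cc(OCOC)c3c(=O)c2CC=C(C)C)c(OCOC)c1 | intermediate
19 | 2-[2,4-bis(methoxymethoxy)phenyl]-5-hydroxy-7-methoxy-3-(3-methylbut-2-en-1-yl)chromen-4-one | COCOc1ccc(-c2oc3cc(OC)cc(O)c3c(=O)c2CC=C(C)C)c(OCOC)c1 | intermediate
20 | 2-[2,4-bis(methoxymethoxy)phenyl]-6-[(dimethylamino)methyl]-5-hydroxy-7-methoxy-3-(3-methylbut-2-en-1-yl)chromen-4-one | COCOc1ccc(-c2oc3cc(OC)c(CN(C)C)c(O)c3c(=O)c2CC=C(C)C)c(OCOC)c1 | intermediate
21 | 2-methylpropanal (isobutyraldehyde) | CC(C)C=O | starting material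
22 | {2-[2,4-bis(methoxymethoxy)phenyl]-5-hydroxy-7-methoxy-3-(3-methylbut-2-en-1-yl)-4-oxochromen-6-yl}-N,N,N-trimethylmethanaminium iodide | COCOc1ccc(-c2oc3cc(OC)c(C[N+](C)(C)C)c(O)c3c(=O)c2CC=C(C)C)c(OCOC)c1.[I-] | intermediate
23 | 2-[2,4-bis(methoxymethoxy)phenyl]-7-methoxy-6-methylidene-3-(3-methylbut-2-en-1-yl)-6H-chromene-4,5-dione | C=C1C(OC)=CC2=C(C1=O)C(=O)C(CC=C(C)C)=C(c1ccc(OCOC)cc1OCOC)O2 | intermediate
24 | 2-[2,4-bis(methoxymethoxy)phenyl]-5-hydroxy-7-methoxy-6-(3-methyl-2-oxobutyl)-3-(3-methylbut-2-en-1-yl)chromen-4-one | COCOc1ccc(-c2oc3cc(OC)c(CC(=O)C(C)C)c(O)c3c(=O)c2CC=C(C)C)c(OCOC)c1 | intermediate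
25 | 2-(2,4-dihydroxyphenyl)-5-hydroxy-7-methoxy-6-(3-methyl-2-oxobutyl)-3-(3-methylbut-2-en-1-yl)chromen-4-one (CNP0291994.0) | COc1cc2oc(-c3ccc(O)cc3O)c(CC=C(C)C)c(=O)c2c(O)c1CC(=O)C(C)C | target

## Step count and least certain steps

Total: 12 steps. Longest linear sequence: 10 steps (steps 1–4 and 7–12, from 1 to 25); the branch to 12 has 2 steps.

Step 7 (key step). Most likely to go wrong: the caesium salt of 12 loses CO2 at 125 °C before it meets 13, since an electron-rich arylpropiolate decarboxylates readily. The aryl anion may also be protonated before it transfers the acyl group, or the phenoxide of 14 may close in the 5-exo mode. Fallback, from 5 and 12 back to 15: 12 is decarboxylated on purpose (CuCl cat., Et3N, MeCN, 60 °C) to 1-ethynyl-2,4-bis(methoxymethoxy)benzene F1. The o-iodophenol 5, F1 and CO are then joined by palladium-catalysed carbonylative Sonogashira coupling (PdCl2(dppf), Et2NH, CO, 60–120 °C). The ynone 14 formed in the flask is cyclised by the secondary amine, through its enaminone, to 15.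

Step 11. Most likely to go wrong: the carbene is consumed by direct addition to 23, or 21 undergoes acyloin or aldol self-condensation faster than the conjugate addition, or 23 oligomerises or is recaptured by the amine set free. The product, an acidic benzyl ketone, could also be benzylated a second time. Fallback, from 20 back to 24: after the same quaternisation, 23 is intercepted by the nitronate of 2-methyl-1-nitropropane (DBU, MeCN) to give rac-2-[2,4-bis(methoxymethoxy)phenyl]-5-hydroxy-7-methoxy-6-(3-methyl-2-nitrobutyl)-3-(3-methylbut-2-en-1-yl)chromen-4-one F2. A Nef reaction (NaOMe, then buffered aqueous TiCl3) converts the secondary nitro group into the ketone of 24.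

Step 10. Most likely to go wrong: aminomethylation at C8 (para to the hydroxyl and also flanked by two oxygens) or at both positions, because the chelated hydroxyl is a weak ortho director. Fallback, from 19 back to 24 (20, 22 and 23 are bypassed): iodination ortho to the free hydroxyl with benzyltrimethylammonium dichloroiodate and CaCO3 in CH2Cl2/MeOH at 0 °C gives 2-[2,4-bis(methoxymethoxy)phenyl]-5-hydroxy-6-iodo-7-methoxy-3-(3-methylbut-2-en-1-yl)chromen-4-one F3. This reagent is known to prefer the position ortho to the free hydroxyl in 5-hydroxy-7-alkoxyflavones; one equivalent only is used, because the prenyl alkene is the competing site. Palladium-catalysed α-arylation of 3-methylbutan-2-one at its methyl group (Pd2(dba)3, Xantphos, K3PO4, toluene, 80 °C) then attaches the complete side chain to give 24.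

Step 8. Most likely to go wrong: slow reaction of the hindered C3 anion with the allylic bromide, attack at the tertiary end of 16 (giving the 1,1-dimethylallyl isomer), or ring opening of 17 to an alkynyl ketone on warming. Fallback, from 15 back to 18: 17 is quenched at −78 °C with I2, a fast trap, to give 2-[2,4-bis(methoxymethoxy)phenyl]-3-iodo-7-methoxy-5-(methoxymethoxy)chromen-4-one F4. The prenyl group is then introduced by Stille coupling with tributyl(3-methylbut-2-en-1-yl)stannane (Pd(PPh3)4, CuI, DMF, 60 °C) to give 18.

Step 3. Most likely to go wrong: over-cleavage and incomplete conversion at the same time, because the two acetals are equivalent and the first cleavage does not slow the second, so material is lost to recycling. Fallback, from 4 back to 7: both acetals are removed (HCl, MeOH) to give 2-iodo-5-methoxybenzene-1,3-diol F5, and HMDS gives [(2-iodo-5-methoxy-1,3-phenylene)bis(oxy)]bis(trimethylsilane) F6. n-BuLi then triggers iodine–lithium exchange and retro-Brook migration of one silyl group only, since there is a single carbanion. The lithium phenoxide is capped in the flask with MOMCl to give [5-methoxy-3-(methoxymethoxy)-2-(trimethylsilyl)phenoxy]trimethylsilane F7. The remaining O–Si bond is hydrolysed on mildly acidic aqueous work-up to 5-methoxy-3-(methoxymethoxy)-2-(trimethylsilyl)phenol F8, whose deprotonation with n-BuLi gives 7, ready for triflation to 8. The desymmetrisation is then no longer statistical, at the price of two extra operations.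

## Further compounds

F1 | step 7 | 1-ethynyl-2,4-bis(methoxymethoxy)benzene | C#Cc1ccc(OCOC)cc1OCOC
F2 | step 11 | rac-2-[2,4-bis(methoxymethoxy)phenyl]-5-hydroxy-7-methoxy-6-(3-methyl-2-nitrobutyl)-3-(3-methylbut-2-en-1-yl)chromen-4-one | COCOc1ccc(-c2oc3cc(OC)c(CC(C(C)C)[N+](=O)[O-])c(O)c3c(=O)c2CC=C(C)C)c(OCOC)c1
F3 | step 10 | 2-[2,4-bis(methoxymethoxy)phenyl]-5-hydroxy-6-iodo-7-methoxy-3-(3-methylbut-2-en-1-yl)chromen-4-one | COCOc1ccc(-c2oc3cc(OC)c(I)c(O)c3c(=O)c2CC=C(C)C)c(OCOC)c1
F4 | step 8 | 2-[2,4-bis(methoxymethoxy)phenyl]-3-iodo-7-methoxy-5-(methoxymethoxy)chromen-4-one | COCOc1ccc(-c2oc3cc(OC)cc(OCOC)c3c(=O)c2I)c(OCOC)c1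
F5 | step 3 | 2-iodo-5-methoxybenzene-1,3-diol | COc1cc(O)c(I)c(O)c1
F6 | step 3 | [(2-iodo-5-methoxy-1,3-phenylene)bis(oxy)]bis(trimethylsilane) | COc1cc(O[Si](C)(C)C)c(I)c(O[Si](C)(C)C)c1
F7 | step 3 | [5-methoxy-3-(methoxymethoxy)-2-(trimethylsilyl)phenoxy]trimethylsilane | COCOc1cc(OC)cc(O[Si](C)(C)C)c1[Si](C)(C)C
F8 | step 3 | 5-methoxy-3-(methoxymethoxy)-2-(trimethylsilyl)phenol | COCOc1cc(OC)cc(O)c1[Si](C)(C)C
A1 | alternative 1 | 6-{(3E)-4-[2,4-bis(methoxymethoxy)phenyl]-2-oxobut-3-en-1-yl}-4-hydroxy-2H-pyran-2-one | O=C(/C=C/c1ccc(OCOC)cc1OCOC)CC1=CC(O)=CC(=O)O1
A2 | alternative 1 | methyl (8E)-9-[2,4-bis(methoxymethoxy)phenyl]-3,5,7-trioxonon-8-enoate | COC(=O)CC(=O)CC(=O)CC(=O)/C=C/c1ccc(OCOC)cc1OCOC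
A3 | alternative 1 | (E)-3-[2,4-bis(methoxymethoxy)phenyl]-1-(2,4,6-trihydroxyphenyl)prop-2-en-1-one | O=C(/C=C/c1ccc(OCOC)cc1OCOC)c1c(O)cc(O)cc1O
A4 | alternative 2 | 2-ethynyl-7-methoxy-5-(methoxymethoxy)-3-(3-methylbut-2-en-1-yl)-6-{[2-(propan-2-yl)-1,3-dioxolan-2-yl]methyl}chromen-4-one | C#Cc1oc2cc(OC)c(CC3(C(C)C)OCCO3)c(OCOC)c2c(=O)c1CC=C(C)C
A5 | alternative 2 | 1-methoxy-1,3-bis(trimethylsilyloxy)buta-1,3-diene | C=C(O[Si](C)(C)C)C=C(OC)O[Si](C)(C)C
A6 | alternative 2 | 2-(2,4-dihydroxyphenyl)-7-methoxy-5-(methoxymethoxy)-3-(3-methylbut-2-en-1-yl)-6-{[2-(propan-2-yl)-1,3-dioxolan-2-yl]methyl}chromen-4-one | COc1cc2oc(-c3ccc(O)cc3O)c(CC=C(C)C)c(=O)c2c(OCOC)c1CC1(C(C)C)OCCO1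
A7 | alternative 3 | 2-[2,4-bis(methoxymethoxy)phenyl]-6-(2-diazoacetyl)-3-(3-methylbut-2-en-1-yl)-4H-pyran-4-one | O=C(C=[N+]=[N-])c1cc(=O)c(CC=C(C)C)c(-c2ccc(OCOC)cc2OCOC)o1
A8 | alternative 3 | rac-tert-butyl[(1-methoxy-5-methylhex-1-yn-4-yl)oxy]dimethylsilane | COC#CCC(O[Si](C)(C)C(C)(C)C)C(C)C
A9 | alternative 3 | rac-2-[2,4-bis(methoxymethoxy)phenyl]-6-{2-[(tert-butyldimethylsilyl)oxy]-3-methylbutyl}-5-hydroxy-7-methoxy-3-(3-methylbut-2-en-1-yl)chromen-4-one | COCOc1ccc(-c2oc3cc(OC)c(CC(O[Si](C)(C)C(C)(C)C)C(C)C)c(O)c3c(=O)c2CC=C(C)C)c(OCOC)c1
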